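**Retrosynthetic overview**
1. The C3 ketone is unmasked last from a dioxolane; the C11–O aryl ether is cut (Mitsunobu) to umbelliferone and a 6-acetoxy-drim-7-en-11-ol.
2. C9–H and C11–OH come from face-selective hydroboration of a 7,9(11)-diene, made by methylenation of an 8-methyl-Δ7-9-enone (IBX dehydrogenation of the 8-methyl-9-ketone).
3. H5 and the C6 oxygen (syn to each other, anti to the C10 methyl) are set together by hydroboration of a 4,4-dimethyl-Δ5 olefin.
4. That olefin comes from deconjugative gem-dimethylation of (R)-Wieland–Miescher ketone, whose quaternary C10 is the only imported stereocentre.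
5. Ring order: carbocyclic rings A and B are present from the start as the fused decalin; the coumarin bicycle is attached last as intact umbelliferone.

Assumption: locants follow drimane numbering (C11 = CH2O on C9, C12 = methyl on C8); the SMILES fixes the target as (5S,6R,9R,10S), the ent-drimane series, so commercial (R)-Wieland–Miescher ketone is the chiral starting material.

**Route**

Step 1
Reactants: 1 (R)-Wieland–Miescher ketone
Product: 2 (4aR,5R)-5-hydroxy-4a-methyl-4,4a,5,6,7,8-hexahydronaphthalen-2(3H)-one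
Conditions: NaBH4 (0.3 equiv), EtOH, −10 to 0 °C; then H2O
Reagents that add atoms: none
Why: Chemoselective borohydride reduction of the saturated C9 ketone over the less electrophilic enone carbonyl, with hydride entering anti to the angular methyl so the new carbinol (9R) has OH cis to that methyl.

Step 2
Reactants: 2 (4aR,5R)-5-hydroxy-4a-methyl-4,4a,5,6,7,8-hexahydronaphthalen-2(3H)-one
Product: 4 (9R,10R)-9-hydroxy-11,12-dinordrim-5-en-3-one, via 4-methyl enone 3 (not isolated)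
Conditions: t-BuOK (3.5 equiv), t-BuOH/THF, 0 °C to rt; MeI (5 equiv)
Reagents that add atoms: iodomethane (CI)
Why: Deconjugative α,α-dialkylation of the extended enolate methylates C4 twice and moves the alkene to C5=C6, a process that tolerates a free secondary hydroxyl as in the classical 4,4-dimethylation of hydroxylated steroidal enones; no stereocentre is formed.

Step 3
Reactants: 4 (9R,10R)-9-hydroxy-11,12-dinordrim-5-en-3-one
Product: 5 (9R,10R)-3,3-(ethylenedioxy)-11,12-dinordrim-5-en-9-ol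
Conditions: ethylene glycol (5 equiv), p-TsOH·H2O (5 mol %), benzene, reflux, Dean–Stark
Reagents that add atoms: ethylene glycol (OCCO)
Why: Acid-catalysed ketalization with azeotropic water removal protects the C3 ketone; C4 is quaternary so the Δ5 alkene cannot migrate, and no stereocentre changes.

Step 4
Reactants: 5 (9R,10R)-3,3-(ethylenedioxy)-11,12-dinordrim-5-en-9-ol
Product: 6 (10R)-3,3-(ethylenedioxy)-11,12-dinordrim-5-en-9-one
Conditions: (n-Pr4N)RuO4 (5 mol %), N-methylmorpholine N-oxide (1.5 equiv), 4 Å MS, CH2Cl2, rt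
Reagents that add atoms: none
Why: Ley–Griffith oxidation converts the hindered secondary alcohol to the ketone under neutral conditions that leave the ketal and alkene intact.

Step 5
Reactants: 6 (10R)-3,3-(ethylenedioxy)-11,12-dinordrim-5-en-9-one
Product: 8 (8S,10R)-3,3-(ethylenedioxy)-11-nordrim-5-en-9-one, via lithium enolate 7 (not isolated)
Conditions: LiN(i-Pr)2 (1.1 equiv), THF, −78 °C; MeI (1.5 equiv), −78 to −20 °C
Reagents that add atoms: iodomethane (CI)
Why: Kinetic enolate alkylation can only occur at C8 because C10 is quaternary, and MeI approaches anti to the C10 methyl; this C8 centre is temporary and any epimer converges at step 8.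

Step 6
Reactants: 8 (8S,10R)-3,3-(ethylenedioxy)-11-nordrim-5-en-9-one
Product: 10 (5S,6R,8S,9R,10R)-3,3-(ethylenedioxy)-11-nordrimane-6,9-diol, via C6-alkylborane 9 (not isolated)
Conditions: BH3·THF (4 equiv), THF, 0 °C to rt; then 3 M NaOH, 30% H2O2, 0 to 40 °C
Reagents that add atoms: hydrogen peroxide (OO)
Why: Brown hydroboration–oxidation adds H and B syn across C5=C6 from the face opposite the axial C10 methyl (B on the less substituted C6), which fixes the trans ring fusion (5S) and, after stereoretentive oxidation, the C6 alcohol (6R) syn to H5; the C9 ketone is reduced at the same time to a temporary carbinol.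

Step 7
Reactants: 10 (5S,6R,8S,9R,10R)-3,3-(ethylenedioxy)-11-nordrimane-6,9-diol
Product: 11 (5S,6R,8S,9R,10R)-6-acetoxy-3,3-(ethylenedioxy)-11-nordriman-9-ol
Conditions: Ac2O (1.2 equiv), pyridine, DMAP (5 mol %), CH2Cl2, 0 °C
Reagents that add atoms: acetic anhydride (CC(=O)OC(C)=O)
Why: Kinetically controlled acylation takes the C6 hydroxyl (one tertiary and one CH2 neighbour) and leaves the C9 hydroxyl, which is wedged between quaternary C10 and methyl-bearing C8.

Step 8
Reactants: 11 (5S,6R,8S,9R,10R)-6-acetoxy-3,3-(ethylenedioxy)-11-nordriman-9-ol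
Product: 13 (5R,6R,10R)-6-acetoxy-3,3-(ethylenedioxy)-11-nordrim-7-en-9-one, via saturated 9-ketone 12 (not isolated)
Conditions: IBX (3.5 equiv), DMSO, rt then 75 °C
Reagents that add atoms: none
Why: IBX first oxidises the carbinol and then dehydrogenates the ketone (Nicolaou IBX dehydrogenation); C10 is quaternary so unsaturation can only enter at C7=C8, and the temporary C8 and C9 centres are erased.

Step 9
Reactants: 13 (5R,6R,10R)-6-acetoxy-3,3-(ethylenedioxy)-11-nordrim-7-en-9-one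
Product: 14 (5S,6R,10R)-6-acetoxy-3,3-(ethylenedioxy)drima-7,9(11)-diene
Conditions: Cp2Ti(μ-CH2)(μ-Cl)AlMe2 (1.3 equiv, toluene), pyridine (cat.), THF, −40 to 0 °C; then 0.1 M NaOH
Reagents that add atoms: Tebbe reagent Cp2Ti(μ-CH2)(μ-Cl)AlMe2 (C[Al-]1(C)C[Ti]([Cl+]1)(C1C=CC=C1)C1C=CC=C1)
Why: Tebbe methylenation uses a small, non-basic titanium methylidene that converts hindered conjugated ketones and, at low temperature, reacts with the ketone in preference to the acetate; no stereocentre is formed.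

Step 10
Reactants: 14 (5S,6R,10R)-6-acetoxy-3,3-(ethylenedioxy)drima-7,9(11)-diene
Product: 16 (5S,6R,9R,10S)-6-acetoxy-3,3-(ethylenedioxy)drim-7-en-11-ol, via B-alkyl-9-BBN adduct 15 (not isolated)
Conditions: 9-BBN (1.5 equiv), THF, 0 °C to rt; then 30% H2O2, aq. NaOAc, 0 °C to rt
Reagents that add atoms: hydrogen peroxide (OO)
Why: Anti-Markovnikov hydroboration with 9-BBN is selective for the 1,1-disubstituted exocyclic alkene (boron to C11) and delivers H to C9 from the face opposite the axial C10 methyl, giving 9R (CH2OH cis to that methyl), while the trisubstituted Δ7 alkene and the acetate survive the buffered oxidation.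

Step 11
Reactants: 16 (5S,6R,9R,10S)-6-acetoxy-3,3-(ethylenedioxy)drim-7-en-11-ol; 17 umbelliferone
Product: 18 (5S,6R,9R,10S)-6-acetoxy-3,3-(ethylenedioxy)-11-[(2-oxo-2H-chromen-7-yl)oxy]drim-7-ene
Conditions: PPh3 (1.5 equiv), DIAD (1.5 equiv), THF, 0 °C to rt
Reagents that add atoms: none
Why: Mitsunobu etherification in which the acidic phenol (pKa about 8) displaces the activated primary oxyphosphonium at C11; C11 is a CH2 so no stereocentre is touched.

Step 12
Reactants: 18 (5S,6R,9R,10S)-6-acetoxy-3,3-(ethylenedioxy)-11-[(2-oxo-2H-chromen-7-yl)oxy]drim-7-ene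
Product: 19 (1R,4R,4aS,8aS)-3,4a,8,8-tetramethyl-7-oxo-4-{[(2-oxo-2H-chromen-7-yl)oxy]methyl}-1,4,4a,5,6,7,8,8a-octahydronaphthalen-1-yl acetate
Conditions: PPTS (0.3 equiv), acetone/H2O (10:1), 50 °C
Reagents that add atoms: water (O)
Why: Mild acid-catalysed ketal hydrolysis is driven by strain release next to the gem-dimethyl carbon and is gentle enough to spare the allylic acetate, the lactone and all four stereocentres.

**Compound list**

1 | (R)-Wieland–Miescher ketone, (8aR)-8a-methyl-3,4,8,8a-tetrahydronaphthalene-1,6(2H,7H)-dione | C[C@@]12CCC(=O)C=C1CCCC2=O | starting material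
2 | (4aR,5R)-5-hydroxy-4a-methyl-4,4a,5,6,7,8-hexahydronaphthalen-2(3H)-one (OH cis to the angular methyl) | C[C@@]12CCC(=O)C=C1CCC[C@H]2O | intermediate
3 | (4aR,5R)-5-hydroxy-1,4a-dimethyl-4,4a,5,6,7,8-hexahydronaphthalen-2(3H)-one (4-methyl enone) | C[C@@]12CCC(=O)C(C)=C1CCC[C@H]2O | intermediate
4 | (9R,10R)-9-hydroxy-11,12-dinordrim-5-en-3-one | C[C@@]12CCC(=O)C(C)(C)C1=CCC[C@H]2O | intermediate
5 | (9R,10R)-3,3-(ethylenedioxy)-11,12-dinordrim-5-en-9-ol | C[C@@]12CCC3(OCCO3)C(C)(C)C1=CCC[C@H]2O | intermediate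
6 | (10R)-3,3-(ethylenedioxy)-11,12-dinordrim-5-en-9-one | C[C@@]12CCC3(OCCO3)C(C)(C)C1=CCCC2=O | intermediate
7 | lithium (10R)-3,3-(ethylenedioxy)-11,12-dinordrima-5,8-dien-9-olate (lithium enolate) | [Li+].C[C@@]12CCC3(OCCO3)C(C)(C)C1=CCC=C2[O-] | intermediate
8 | (8S,10R)-3,3-(ethylenedioxy)-11-nordrim-5-en-9-one (major C8 epimer, methyl trans to the C10 methyl) | C[C@@]12CCC3(OCCO3)C(C)(C)C1=CC[C@H](C)C2=O | intermediate
9 | 6-(dihydroboranyl)-9-(dihydroboranyloxy)-3,3-(ethylenedioxy)-11-nordrimane (H5 and C6–B syn, anti to the C10 methyl) | C[C@@]12CCC3(OCCO3)C(C)(C)[C@H]1[C@H](B)C[C@H](C)[C@H]2OB | intermediate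
10 | (5S,6R,8S,9R,10R)-3,3-(ethylenedioxy)-11-nordrimane-6,9-diol | C[C@@]12CCC3(OCCO3)C(C)(C)[C@H]1[C@H](O)C[C@H](C)[C@H]2O | intermediate
11 | (5S,6R,8S,9R,10R)-6-acetoxy-3,3-(ethylenedioxy)-11-nordriman-9-ol | C[C@@]12CCC3(OCCO3)C(C)(C)[C@H]1[C@H](OC(C)=O)C[C@H](C)[C@H]2O | intermediate
12 | (5R,6R,8S,10R)-6-acetoxy-3,3-(ethylenedioxy)-11-nordriman-9-one | C[C@@]12CCC3(OCCO3)C(C)(C)[C@H]1[C@H](OC(C)=O)C[C@H](C)C2=O | intermediate
13 | (5R,6R,10R)-6-acetoxy-3,3-(ethylenedioxy)-11-nordrim-7-en-9-one | C[C@@]12CCC3(OCCO3)C(C)(C)[C@H]1[C@H](OC(C)=O)C=C(C)C2=O | intermediate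
14 | (5S,6R,10R)-6-acetoxy-3,3-(ethylenedioxy)drima-7,9(11)-diene | C[C@@]12CCC3(OCCO3)C(C)(C)[C@H]1[C@H](OC(C)=O)C=C(C)C2=C | intermediate
15 | 9-[6-acetoxy-3,3-(ethylenedioxy)drim-7-en-11-yl]-9-borabicyclo[3.3.1]nonane (H9 anti to the C10 methyl) | C[C@@]12CCC3(OCCO3)C(C)(C)[C@H]1[C@H](OC(C)=O)C=C(C)[C@H]2CB1C2CCCC1CCC2 | intermediate
16 | (5S,6R,9R,10S)-6-acetoxy-3,3-(ethylenedioxy)drim-7-en-11-ol | C[C@@]12CCC3(OCCO3)C(C)(C)[C@H]1[C@H](OC(C)=O)C=C(C)[C@H]2CO | intermediate
17 | umbelliferone (7-hydroxy-2H-chromen-2-one) | Oc1ccc2ccc(=O)oc2c1 | starting material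
18 | (5S,6R,9R,10S)-6-acetoxy-3,3-(ethylenedioxy)-11-[(2-oxo-2H-chromen-7-yl)oxy]drim-7-ene | C[C@@]12CCC3(OCCO3)C(C)(C)[C@H]1[C@H](OC(C)=O)C=C(C)[C@H]2COc1ccc2ccc(=O)oc2c1 | intermediate
19 | (1R,4R,4aS,8aS)-3,4a,8,8-tetramethyl-7-oxo-4-{[(2-oxo-2H-chromen-7-yl)oxy]methyl}-1,4,4a,5,6,7,8,8a-octahydronaphthalen-1-yl acetate, CNP0140705.2 | CC(=O)O[C@@H]1C=C(C)[C@@H](COc2ccc3ccc(=O)oc3c2)[C@]2(C)CCC(=O)C(C)(C)[C@@H]12 | target

**Step count and risks**

Total step count: 12. Longest linear sequence: 12 steps (1 to 19); umbelliferone 17 is used as bought.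

Three steps most likely to fail:

Step 7 (site-selective acetylation of diol 10). The selectivity rests only on the rate difference between two hindered secondary alcohols. Fallback, setting out from 8 and coming back at 11: reduce 8 with LiAlH4 (THF, 0 °C) to (8S,9R,10R)-3,3-(ethylenedioxy)-11-nordrim-5-en-9-ol F1. Silylate it with t-BuMe2SiOTf/2,6-lutidine to the 9-silyl ether F2. Hydroborate–oxidise (BH3·THF; NaOH/H2O2) to the 6-alcohol F3, acetylate (Ac2O, DMAP) to the 6-acetate F4, and desilylate with Bu4NF/AcOH to reach 11. The two oxygens are then told apart by order of introduction and not by rate.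

Step 9 (methylenation of a hindered enone beside an ester, giving an acid-labile dienyl acetate). Fallback, setting out from 10 and coming back at 14: silylate the C6 hydroxyl of 10 selectively (Et3SiCl, imidazole) to the 6-triethylsilyl ether F5. Oxidise and dehydrogenate with IBX to the silyloxy enone F6. Methylenate by a plain Wittig reaction (Ph3P=CH2, toluene, 80 °C, no ester present) to the silyloxy diene F7. Cleave the silyl ether with Bu4NF to the dienol F8 and acetylate (Ac2O, DMAP) to reach 14.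

Step 11 (Mitsunobu at a β-branched, neopentyl-like primary carbinol). Fallback, setting out from 16 and coming back at 18: convert 16 with Tf2O/2,6-di-tert-butyl-4-methylpyridine (CH2Cl2, −78 °C) into the C11 triflate F9. Displace it with the caesium phenoxide of 17 (Cs2CO3, MeCN, 0 °C to rt) to give 18 by direct SN2 alkylation.

**Further compounds**

F1 | step 7 | (8S,9R,10R)-3,3-(ethylenedioxy)-11-nordrim-5-en-9-ol | C[C@@]12CCC3(OCCO3)C(C)(C)C1=CC[C@H](C)[C@H]2O
F2 | step 7 | (8S,9R,10R)-9-(tert-butyldimethylsilyloxy)-3,3-(ethylenedioxy)-11-nordrim-5-ene | C[C@@]12CCC3(OCCO3)C(C)(C)C1=CC[C@H](C)[C@H]2O[Si](C)(C)C(C)(C)C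
F3 | step 7 | (5S,6R,8S,9R,10R)-9-(tert-butyldimethylsilyloxy)-3,3-(ethylenedioxy)-11-nordriman-6-ol | C[C@@]12CCC3(OCCO3)C(C)(C)[C@H]1[C@H](O)C[C@H](C)[C@H]2O[Si](C)(C)C(C)(C)C
F4 | step 7 | (5S,6R,8S,9R,10R)-6-acetoxy-9-(tert-butyldimethylsilyloxy)-3,3-(ethylenedioxy)-11-nordrimane | C[C@@]12CCC3(OCCO3)C(C)(C)[C@H]1[C@H](OC(C)=O)C[C@H](C)[C@H]2O[Si](C)(C)C(C)(C)C
F5 | step 9 | (5S,6R,8S,9R,10R)-3,3-(ethylenedioxy)-6-(triethylsilyloxy)-11-nordriman-9-ol | C[C@@]12CCC3(OCCO3)C(C)(C)[C@H]1[C@H](O[Si](CC)(CC)CC)C[C@H](C)[C@H]2O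
F6 | step 9 | (5R,6R,10R)-3,3-(ethylenedioxy)-6-(triethylsilyloxy)-11-nordrim-7-en-9-one | C[C@@]12CCC3(OCCO3)C(C)(C)[C@H]1[C@H](O[Si](CC)(CC)CC)C=C(C)C2=O
F7 | step 9 | (5S,6R,10R)-3,3-(ethylenedioxy)-6-(triethylsilyloxy)drima-7,9(11)-diene | C[C@@]12CCC3(OCCO3)C(C)(C)[C@H]1[C@H](O[Si](CC)(CC)CC)C=C(C)C2=C
F8 | step 9 | (5S,6R,10R)-3,3-(ethylenedioxy)drima-7,9(11)-dien-6-ol | C[C@@]12CCC3(OCCO3)C(C)(C)[C@H]1[C@H](O)C=C(C)C2=C
F9 | step 11 | (5S,6R,9R,10S)-6-acetoxy-3,3-(ethylenedioxy)drim-7-en-11-yl trifluoromethanesulfonate | C[C@@]12CCC3(OCCO3)C(C)(C)[C@H]1[C@H](OC(C)=O)C=C(C)[C@H]2COS(=O)(=O)C(F)(F)F
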